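**Plan**

- Retrosynthesis: cut C3–Br first (late electrophilic bromination), restore a C2 ester as the handle left by the ring-forming chemistry, cut N1–C7a of the pyrrole ring back to an α-azidocinnamate, then cut C2=C3 to 2,4-dibromobenzaldehyde and methyl azidoacetate.
- Forward: a condensation joins C2 to C3; thermolysis of the vinyl azide closes the only ring built on the route (the pyrrole ring, through N1–C7a); ester hydrolysis, protodecarboxylation and C3 bromination complete the target.
- Enabling feature: the carbons ortho to C3a are C4 and C7a; C4 already carries bromine (C6 too, both brought in with the aldehyde), so nitrogen can only bond to C7a–H and the benzo ring never needs halogenation.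
- Stereochemistry: the target has no stereocentre; the only stereo-element on the route is the Z olefin of the azidocinnamate, set in the condensation and erased on aromatisation.

Key step: step 2

Assumption: the target is achiral, so "single enantiomer" reduces to the constitution shown; the transient intermediates 3, 5 and 6 are racemic and their stereocentres vanish. Methyl azidoacetate is taken as a commercial reagent and handled in solution behind a blast shield.

**Route**

Step 1
Reactants: 1 2,4-dibromobenzaldehyde; 2 methyl azidoacetate
Product: 4 methyl (Z)-2-azido-3-(2,4-dibromophenyl)acrylate, via aldol adduct 3 (not isolated)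
Conditions: NaOMe (4 equiv), 2 (4 equiv), MeOH, −15 → 0 °C; cold aq. NH4Cl
Reagents that add atoms: none
Why: Knoevenagel-type aldol condensation (first stage of the Hemetsberger–Knittel sequence), in which the enolate of 2 adds to the electron-poor aldehyde and the sodium aldolate of 3 loses hydroxide by E1cB; the olefin should form as the Z isomer (aryl trans to the ester) because that is the less strained geometry, and the low temperature keeps the azide, the aryl bromides and the matching methyl ester intact.

Step 2
Reactants: 4 methyl (Z)-2-azido-3-(2,4-dibromophenyl)acrylate
Product: 7 methyl 4,6-dibromo-1H-indole-2-carboxylate, via 2H-azirine 5 (not isolated), via 7aH-indole tautomer 6 (not isolated)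
Conditions: xylenes, 140 °C, slow addition of 4 to the refluxing solvent (final ≤0.05 M), argon
Reagents that add atoms: none
Why: At 140 °C the vinyl azide loses dinitrogen to give a singlet vinyl nitrene that is in equilibrium with 2H-azirine 5. The aryl-conjugated nitrene closes the pyrrole ring by a 6π 1,5-electrocyclisation over the five-atom array N1–C2–C3–C3a–C7a, forming the N1–C7a bond and giving 7aH-indole 6, and a [1,5]-hydrogen shift from C7a to N1 then restores aromaticity to give 7. This is the Hemetsberger–Knittel indole synthesis, formally an intramolecular nitrene amination of an aryl C–H bond. No stereocentre is created in 7, since those of 5 and 6 are transient and racemic. The step needs regioselectivity between the two carbons ortho to C3a, and the substrate secures it because the future C4 carries bromine and has no hydrogen to shift, leaving C7a–H as the only productive site. The aryl C–Br bonds and the ester should be inert at this temperature without metal or base, and dilution with slow addition suppresses bimolecular reactions of the nitrene and azirine.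

Step 3
Reactants: 7 methyl 4,6-dibromo-1H-indole-2-carboxylate
Product: 8 4,6-dibromo-1H-indole-2-carboxylic acid
Conditions: LiOH·H2O (4 equiv), THF/MeOH/H2O, 50 °C; then 1 M HCl to pH 2
Reagents that add atoms: lithium hydroxide, [Li+].[OH-], used in water, O (the hydroxide/water oxygen becomes the carboxyl OH)
Why: Saponification (BAc2 ester hydrolysis) of an unhindered methyl ester, in which the indole N–H and the two aryl bromides, not activated for SNAr, should pass unchanged and acidification precipitates the acid.

Step 4
Reactants: 8 4,6-dibromo-1H-indole-2-carboxylic acid
Product: 9 4,6-dibromo-1H-indole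
Conditions: Ag2CO3 (10 mol %), AcOH (5 mol %), DMSO, 120 °C
Reagents that add atoms: none
Why: Silver-catalysed protodecarboxylation of a heteroaryl-2-carboxylic acid, in which the silver carboxylate extrudes CO2 next to the ring nitrogen and the resulting C2–silver species is protonated by acetic acid or fresh 8; Ag(I) at 120 °C should leave the C–Br bonds alone, which a copper/quinoline decarboxylation above 200 °C would put at risk.

Step 5
Reactants: 9 4,6-dibromo-1H-indole
Product: 10 3,4,6-tribromo-1H-indole
Conditions: NBS (1.0 equiv), DMF, 0 °C, dark; aq. Na2S2O3/NaHCO3
Reagents that add atoms: N-bromosuccinimide, O=C1CCC(=O)N1Br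
Why: Electrophilic aromatic substitution with NBS at C3, the enamine-like and most nucleophilic carbon of an N–H indole; the benzo ring is deactivated by its two bromines and C2 reacts only after C3, so one equivalent at 0 °C should stop at monobromination despite the peri C4–Br.

**Compound list**

1 | 2,4-dibromobenzaldehyde | O=Cc1ccc(Br)cc1Br | starting material
2 | methyl azidoacetate | COC(=O)CN=[N+]=[N-] | starting material
3 | methyl 2-azido-3-(2,4-dibromophenyl)-3-hydroxypropanoate (aldol adduct, racemic diastereomer mixture, present as its sodium alkoxide) | COC(=O)C(N=[N+]=[N-])C(O)c1ccc(Br)cc1Br | intermediate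
4 | methyl (Z)-2-azido-3-(2,4-dibromophenyl)acrylate | COC(=O)/C(N=[N+]=[N-])=C/c1ccc(Br)cc1Br | intermediate
5 | methyl 2-(2,4-dibromophenyl)-2H-azirine-3-carboxylate (racemic) | COC(=O)C1=NC1c1ccc(Br)cc1Br | intermediate
6 | methyl 4,6-dibromo-7aH-indole-2-carboxylate (racemic) | COC(=O)C1=NC2C=C(Br)C=C(Br)C2=C1 | intermediate
7 | methyl 4,6-dibromo-1H-indole-2-carboxylate | COC(=O)c1cc2c(Br)cc(Br)cc2[nH]1 | intermediate
8 | 4,6-dibromo-1H-indole-2-carboxylic acid | OC(=O)c1cc2c(Br)cc(Br)cc2[nH]1 | intermediate
9 | 4,6-dibromo-1H-indole | Brc1cc(Br)c2cc[nH]c2c1 | intermediate
10 | 3,4,6-tribromo-1H-indole | Brc1cc(Br)c2c(Br)c[nH]c2c1 | target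

**Count**

Total steps: 5. Longest linear sequence: 5 steps (from 1).

**Steps most likely to fail**

Step 1. Base-induced decomposition of the azidoacetate enolate and hydroxide-mediated ester hydrolysis may outrun the slow dehydration of the hindered ortho-bromo aldolate. The fallback separates C–C bond formation from elimination. It sets out from 1 and 2, which are combined with NaOMe in MeOH at −30 °C and quenched cold with NH4Cl so that aldol 3 is isolated. Treatment of 3 with MsCl and Et3N in CH2Cl2 at 0 °C should give methyl 2-azido-3-(2,4-dibromophenyl)-3-(methylsulfonyloxy)propanoate F1, which eliminates in the same flask under the amine base. The fallback comes back to the route at 4.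

Step 4. Decarboxylation may stall at the silver carboxylate, or reductive loss of bromine may compete at the temperature required. The fallback removes the C2 carbon as carbon monoxide instead. It sets out from ester 7, which is reduced with DIBAL-H (THF, −78 → 0 °C) to (4,6-dibromo-1H-indol-2-yl)methanol F2. Oxidation with MnO2 in CH2Cl2 should give 4,6-dibromo-1H-indole-2-carbaldehyde F3. Tsuji–Wilkinson decarbonylation with RhCl(PPh3)3 in xylene at 140 °C then comes back to the route at 9.

Step 5. Over-bromination at C2, and acid- or light-induced degradation of the N–H 3-bromoindole during isolation, may erode the material. The fallback shields N1 and C2 with a bulky silyl group. It sets out from 9, which is silylated (NaH, TIPSCl, THF, 0 °C) to 4,6-dibromo-1-(triisopropylsilyl)-1H-indole F4. Bromination with NBS in THF at −78 °C should give 3,4,6-tribromo-1-(triisopropylsilyl)-1H-indole F5. Desilylation with TBAF in THF at 0 °C comes back to the route at 10.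

**Further compounds**

F1 | step 1 | methyl 2-azido-3-(2,4-dibromophenyl)-3-(methylsulfonyloxy)propanoate (diastereomer mixture) | COC(=O)C(N=[N+]=[N-])C(OS(C)(=O)=O)c1ccc(Br)cc1Br
F2 | step 4 | (4,6-dibromo-1H-indol-2-yl)methanol | OCc1cc2c(Br)cc(Br)cc2[nH]1
F3 | step 4 | 4,6-dibromo-1H-indole-2-carbaldehyde | O=Cc1cc2c(Br)cc(Br)cc2[nH]1
F4 | step 5 | 4,6-dibromo-1-(triisopropylsilyl)-1H-indole | CC(C)[Si](C(C)C)(C(C)C)n1ccc2c(Br)cc(Br)cc21
F5 | step 5 | 3,4,6-tribromo-1-(triisopropylsilyl)-1H-indole | CC(C)[Si](C(C)C)(C(C)C)n1cc(Br)c2c(Br)cc(Br)cc21
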